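All constants are assumed; the rest is arithmetic.

In a one-step world the catalyst waits in one place; this flask runs two cycles on one free catalyst, so I count where it waits.

    partner + catalyst intermediate B → free catalyst + second product (k1 = 15000 M⁻¹ s⁻¹)
    gas ⇌ partner, rate k2*(csat - [partner]) (k2 = 0.14 s⁻¹, csat = 0.034 mM)
    partner → decomposed reagent (k3 = 0.031 s⁻¹)
    partner + catalyst intermediate A → free catalyst + target (k4 = 8000 M⁻¹ s⁻¹)
    starting material + free catalyst ⇌ catalyst intermediate A (K5 = 1.4 × 10⁵ M⁻¹, k5 = 4000 M⁻¹ s⁻¹)
    second substrate + free catalyst ⇌ catalyst intermediate B (K6 = 32000 M⁻¹, k6 = 8400 M⁻¹ s⁻¹)

starting material 0.20 mM; second substrate 0.200 mM; gas 0.034 mM (held); free catalyst 4.8 µM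

- at the start none of partner is dissolved
- what is bound to the catalyst counts as converted
- charge of starting material (flask): 0.20 mM

1. the form that holds most of the catalyst when 10% of the starting material are converted (free catalyst / catalyst intermediate A / catalyst intermediate B)
2. its share of the catalyst then

I write x for the fraction of starting material still free, and u for dissolved partner as a fraction of its saturation value.

**First instants.** No partner is dissolved yet. By the forward steps alone, second substrate captures free catalyst 2.1 times as fast as starting material, so I expect catalyst intermediate B to lead at first. Falling back is slower for intermediate A, at 1.71 min⁻¹, than for intermediate B, at 15.8 min⁻¹.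

**Middle.** The gas feeds partner with a relaxation time of 5.85 s. With decomposition running and no catalyst taking partner, u tends to a ceiling of 81.9%. At that ceiling, partner clears intermediate A at 13.4 min⁻¹ and intermediate B at 25.1 min⁻¹. With full charges I get:

hold of A = 48 min⁻¹ / (1.71 min⁻¹ + 13.4 min⁻¹) = 3.18

hold of B = 100 min⁻¹ / (15.8 min⁻¹ + 25.1 min⁻¹) = 2.47

I call capture per free catalyst over exit per bound catalyst the hold number of a form; the hold of A is the number carried forward here. It gives that form's amount over free catalyst, and for intermediate A it scales with x. The hold of A is larger than the hold of B, so I name intermediate A as the resting state. Its share is its hold over one plus both holds, 47.8%. This is a first figure, taken at full charges and at the ceiling.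

**End.** The hold of A reaches one at x = 31.4%. Below that crossing, I expect free catalyst to outweigh intermediate A.

The forecast names catalyst intermediate A at 51%, on the ground that “A barely dissociates and reacts more slowly with the partner”. It stands above my figure.

The flask gives catalyst intermediate A at 50.3%, within the forecast's margin, at 0.772 min. With 0.7 of the charge converted, at 5.59 min, the rate of making target is 0.90 of the rate at 10% conversion. At 5.00 min, x is 36.8% and partner is 0.0232 mM, so the hold of A is 1.37, and intermediate A over free catalyst stands at 1.38.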